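X is conserved here: the scheme moves it among free X, Z, J.Z and X.Z, and each X.Z holds two of it.

    X + D ⇌ G + Z, settled at all times (K1 = 1.2)
    J + Z → J.Z (k2 = 0.11 /M/s)
    X + Z → X.Z (k3 = 0.49 /M/s)

the same everywhere: D 0.100 M; time 1.0 min
- eta: X 0.10 M; J 0.300 M (fed, over 40 s); all else is in the flask from the start; the feed brings no volume worth counting
- alpha: X 0.10 M; J 0.300 M; everything together at the start
- theta: X 0.10 M (fed, over 40 s); J 0.300 M; all else is in the flask from the start; the feed brings no volume worth counting

- in percentages every species weighs as the X in it: one X.Z counts as two
- run time (eta): 1.0 min

1. the flask that comes out highest in amount of X.Z, in percent of the X charged, or "all alike" when all lie within 1.5 percentage points (eta / alpha / theta / all alike)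
2. X.Z at the end, in percent of the X charged, eta
3. X.Z at the end, in percent of the X charged, alpha
4. X.Z at the end, in percent of the X charged, theta

I treat Z as a tank with two parallel drains, each pseudo-first-order for as long as cJ and cX hold still: one to J, with rate constant 0.11 /M/s times cJ, and one to X, with 0.49 /M/s times cX. X.Z gains the upper hand while the X drain is the wider, so I look for the moment the two drains are equal.

The fast balance comes first. With X and D charged equally, cZ over cX is the square root of 1.2, so free X starts at 0.0477 M in alpha and in eta. In alpha the J drain is already 1.41 times the X drain, wider than it from the first moment. Theta starts with no X in the flask, so its X drain starts shut. Eta starts with no J, so the X drain leads there, and I pick eta.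

With cX frozen, eta's drains match at cJ of 0.212 M, which the feed reaches at 28.3 s.

The frozen cX is the weak link, since X.Z eats the pool of X plus Z. I let free X stay half of that pool and leave the J drain out of the pool's loss, so in eta the pool falls as one over one plus 0.0245 /s times time. Setting the drains equal again gives the crossing time, the moment the J drain overtakes the X drain, at 19.9 s. By then my reckoning has about 32.8% of the X standing as X.Z in eta, counting the pool's loss as X.Z; I commit to that figure for the crossing, not for the end of the run.

The forecast gives eta as highest, with 49%, 38% and 24% for eta, alpha and theta: “Feeding J late leaves Z with only X to react with at first”.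

The simulation gives 48.7% of X.Z in eta, 37.8% in alpha and 24.4% in theta, so eta stands highest. In eta half of the X.Z turnover up to the asked time is done by 0.226 min and half of the J.Z turnover by 0.542 min, with my reckoned crossing at 0.332 min between them. With 0.75 M of J fed over the same time, the same reckoning puts the crossing at 9.61 s, earlier than in eta, and that neighbour ends at 39.9% of X.Z.

The numbers are assumed; the result is computed.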